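The C6'–C8'' biaryl bond is never made by coupling: flavone ring A is grown around the carbon that already carries ring B. C8'' lies between the oxygen-bearing carbons C7'' and C8a'', and the 1,3,5-oxygen pattern of ring A (C5'', C7'', C8a'') is that of a folded triketide. One methoxide-driven Claisen closure of methyl 6-(4,5-dibenzyloxy-2-bromophenyl)-3,5-dioxohexanoate 7 therefore forms C8''–C8a'' and gives the symmetric 2-arylphloroglucinol 9. Acetylation, chalcone formation and oxidative closure give the 8-arylluteolin. The bromine, a silent handle until then, becomes a boronate for a rhodium-catalysed enantioselective addition to a chromone that sets (2R), and one hydrogenolysis frees all eight phenols.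

Key step: step 5

Remark: the flavanone C2 centre is read from the SMILES as (R), and 3,4-bis(benzyloxy)benzaldehyde is taken to be purchasable.

Step 1
Reactants: 1 3,4-dihydroxyphenylacetic acid
Product: 2 benzyl 2-[3,4-bis(benzyloxy)phenyl]acetate
Conditions: BnBr (3.5 equiv), K2CO3 (4 equiv), DMF, 60 °C
Reagents that add atoms: benzyl bromide, BrCc1ccccc1
Why: Williamson etherification of both phenols and alkylation of the carboxylate under one mild base mask all three acidic sites as groups that tolerate the later strong-base steps.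

Step 2
Reactants: 2 benzyl 2-[3,4-bis(benzyloxy)phenyl]acetate
Product: 3 benzyl 2-[4,5-bis(benzyloxy)-2-bromophenyl]acetate
Conditions: N-bromosuccinimide (1.05 equiv), MeCN, 0 °C to rt, dark
Reagents that add atoms: N-bromosuccinimide, O=C1CCC(=O)N1Br
Why: electrophilic aromatic bromination goes para to the C3 benzyloxy group and ortho to the side chain, the only position that is alkoxy-activated and not flanked on both sides, as is usual for 3,4-dialkoxyphenylacetic acid derivatives.

Step 3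
Reactants: 3 benzyl 2-[4,5-bis(benzyloxy)-2-bromophenyl]acetate
Product: 4 2-[4,5-bis(benzyloxy)-2-bromophenyl]-N-methoxy-N-methylacetamide
Conditions: MeNHOMe·HCl (1.6 equiv), i-PrMgCl (3.2 equiv), THF, −20 to 0 °C
Reagents that add atoms: N,O-dimethylhydroxylamine hydrochloride, CNOC.Cl
Why: aminolysis of the ester by the chloromagnesium amide gives the Weinreb amide, a mono-acylating agent that avoids the ketene formation of an arylacetyl chloride, and the electron-rich aryl bromide does not undergo halogen–magnesium exchange at this temperature.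

Step 4
Reactants: 5 methyl acetoacetate; 4 2-[4,5-bis(benzyloxy)-2-bromophenyl]-N-methoxy-N-methylacetamide
Product: 7 methyl 6-[4,5-bis(benzyloxy)-2-bromophenyl]-3,5-dioxohexanoate, via dilithio methyl acetoacetate dianion 6 (not isolated)
Conditions: 5 (2.5 equiv), LiN(i-Pr)2 (5.0 equiv), THF, 0 °C; then 4, −78 to 0 °C; aq NH4Cl
Reagents that add atoms: none
Why: Claisen-type γ-acylation of the acetoacetate dianion at its terminal carbon by the Weinreb amide stops at the ketone because the chelated adduct collapses only on work-up, and the excess dianion absorbs any proton transfer from the benzylic position.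

Step 5
Reactants: 7 methyl 6-[4,5-bis(benzyloxy)-2-bromophenyl]-3,5-dioxohexanoate
Product: 9 2-[4,5-bis(benzyloxy)-2-bromophenyl]benzene-1,3,5-triol, via 2-arylcyclohexane-1,3,5-trione 8 (not isolated)
Conditions: NaOMe (5 equiv), MeOH, 80 °C (sealed tube), argon; then 1 M HCl, 0 °C
Reagents that add atoms: none
Why: Methoxide equilibrates the anions of the chain, and the minor enolate at the benzylic carbon (acidified by the aryl ring and the adjacent ketone) adds to the ester carbonyl, expels methoxide and leaves a 2-aryl-1,3,5-trione that enolises to the phloroglucinol. The closest known reaction type is the alkoxide-mediated intramolecular Claisen (Dieckmann-type) cyclisation of 3,5-dioxoalkanoates to phloroglucinols and of 6-aryl-5-oxohexanoates to 2-arylcyclohexane-1,3-diones. The one ring formed, flavone ring A, closes in a 6-exo-trig mode, the enolate carbon attacking a carbonyl whose oxygen lies outside the new ring. No stereocentre is created. The step needs C-acylation to win over O-acylation to the 4-hydroxy-2-pyranone and over retro-Claisen cleavage: lactone formation is reversible in methanolic methoxide whereas aromatisation of the carbocycle is not, and the diketone is shielded from cleavage as its enolate. Because the triol is symmetric about the biaryl axis, the following acylation meets only one kind of free ring position.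

Step 6
Reactants: 9 2-[4,5-bis(benzyloxy)-2-bromophenyl]benzene-1,3,5-triol
Product: 11 1-[3-(4,5-bis(benzyloxy)-2-bromophenyl)-2,4,6-trihydroxyphenyl]ethan-1-one, via ketiminium chloride 10 (not isolated)
Conditions: MeCN (5 equiv), ZnCl2 (1.2 equiv), HCl (g), Et2O, 0 °C; then H2O, 90 °C
Reagents that add atoms: acetonitrile, CC#N; water, O
Why: Hoesch acylation puts the nitrilium electrophile on one of the two equivalent free positions of the phloroglucinol ring, the precipitated ketiminium salt resists a second acylation and is hydrolysed by hot water, and the less nucleophilic bromocatechol ring and its benzyl ethers should be spared at 0 °C.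

Step 7
Reactants: 11 1-[3-(4,5-bis(benzyloxy)-2-bromophenyl)-2,4,6-trihydroxyphenyl]ethan-1-one
Product: 12 1-[4,6-bis(benzyloxy)-3-(4,5-bis(benzyloxy)-2-bromophenyl)-2-hydroxyphenyl]ethan-1-one
Conditions: BnBr (2.1 equiv), K2CO3 (2.2 equiv), acetone, 56 °C
Reagents that add atoms: benzyl bromide, BrCc1ccccc1
Why: Williamson etherification should take the non-chelated para hydroxyl first and then the less hindered of the two chelated ortho hydroxyls, leaving free the one wedged between the acetyl group and the twisted bromoaryl ring, which is the oxygen that must become O1''.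

Step 8
Reactants: 12 1-[4,6-bis(benzyloxy)-3-(4,5-bis(benzyloxy)-2-bromophenyl)-2-hydroxyphenyl]ethan-1-one; 13 3,4-bis(benzyloxy)benzaldehyde
Product: 14 (E)-1-[4,6-bis(benzyloxy)-3-(4,5-bis(benzyloxy)-2-bromophenyl)-2-hydroxyphenyl]-3-[3,4-bis(benzyloxy)phenyl]prop-2-en-1-one
Conditions: KOH (50% aq), EtOH/THF, rt
Reagents that add atoms: none
Why: Claisen–Schmidt condensation of the methyl ketone enolate with the non-enolisable aldehyde, followed by dehydration, gives the conjugated (E)-enone.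

Step 9
Reactants: 14 (E)-1-[4,6-bis(benzyloxy)-3-(4,5-bis(benzyloxy)-2-bromophenyl)-2-hydroxyphenyl]-3-[3,4-bis(benzyloxy)phenyl]prop-2-en-1-one
Product: 15 5,7-bis(benzyloxy)-8-[4,5-bis(benzyloxy)-2-bromophenyl]-2-[3,4-bis(benzyloxy)phenyl]-4H-chromen-4-one
Conditions: I2 (10 mol %), DMSO, 120 °C
Reagents that add atoms: none
Why: the iodine/DMSO oxidative cyclisation of a 2'-hydroxychalcone closes the pyranone through the only free phenol, with DMSO as terminal oxidant, so the aryl group ends at C8''.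

Step 10
Reactants: 15 5,7-bis(benzyloxy)-8-[4,5-bis(benzyloxy)-2-bromophenyl]-2-[3,4-bis(benzyloxy)phenyl]-4H-chromen-4-one
Product: 16 5,7-bis(benzyloxy)-8-[4,5-bis(benzyloxy)-2-(4,4,5,5-tetramethyl-1,3,2-dioxaborolan-2-yl)phenyl]-2-[3,4-bis(benzyloxy)phenyl]-4H-chromen-4-one
Conditions: bis(pinacolato)diboron (1.5 equiv), Pd2(dba)3 (2.5 mol %), XPhos (10 mol %), KOAc (3 equiv), 1,4-dioxane, 100 °C
Reagents that add atoms: bis(pinacolato)diboron, CC1(C)OB(B2OC(C)(C)C(C)(C)O2)OC1(C)C
Why: Miyaura borylation with a bulky electron-rich biarylphosphine should insert into the electron-rich, ortho-substituted aryl bromide, acetate is too weak a base for homocoupling, and no free phenol is left to attack the arylpalladium intermediate.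

Step 11
Reactants: 17 5,7-dihydroxychromone
Product: 18 5,7-bis(benzyloxy)-4H-chromen-4-one
Conditions: BnBr (3 equiv), K2CO3 (4 equiv), DMF, 70 °C
Reagents that add atoms: benzyl bromide, BrCc1ccccc1
Why: Williamson etherification with excess halide in warm DMF overcomes the hydrogen bond of the C5 hydroxyl to the carbonyl and gives the acceptor with the same protecting group as the rest of the molecule.

Step 12
Reactants: 16 5,7-bis(benzyloxy)-8-[4,5-bis(benzyloxy)-2-(4,4,5,5-tetramethyl-1,3,2-dioxaborolan-2-yl)phenyl]-2-[3,4-bis(benzyloxy)phenyl]-4H-chromen-4-one; 18 5,7-bis(benzyloxy)-4H-chromen-4-one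
Product: 19 (2R)-5,7-bis(benzyloxy)-2-{4,5-bis(benzyloxy)-2-[5,7-bis(benzyloxy)-2-(3,4-bis(benzyloxy)phenyl)-4-oxo-4H-chromen-8-yl]phenyl}-2,3-dihydro-4H-chromen-4-one
Conditions: 18 (2 equiv), [RhCl(C2H4)2]2 (2.5 mol %), (1R,4R)-2,5-diphenylbicyclo[2.2.2]octa-2,5-diene (5.5 mol %), K3PO4 (1 equiv, aq), 1,4-dioxane/H2O (10:1), 50 °C
Reagents that add atoms: none
Why: in this rhodium-catalysed asymmetric 1,4-addition of an arylboron reagent to a chromone, the aryl–rhodium species formed by transmetalation inserts into C2=C3 of 18 and water protonates the rhodium enolate, the C2-symmetric diene exposing one face of the bound chromone so that the (1R,4R) ligand is expected, from its sense of induction with cyclic enones, to give the (2R) centre (its mirror image would serve if the sense proved opposite), while the 2-substituted flavone of 16 is no competing acceptor and the mild base spares the flavanone from ring opening.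

Step 13
Reactants: 19 (2R)-5,7-bis(benzyloxy)-2-{4,5-bis(benzyloxy)-2-[5,7-bis(benzyloxy)-2-(3,4-bis(benzyloxy)phenyl)-4-oxo-4H-chromen-8-yl]phenyl}-2,3-dihydro-4H-chromen-4-one
Product: 20 (2R)-2-{2-[2-(3,4-dihydroxyphenyl)-5,7-dihydroxy-4-oxo-4H-chromen-8-yl]-4,5-dihydroxyphenyl}-5,7-dihydroxy-2,3-dihydro-4H-chromen-4-one
Conditions: H2 (1 atm), Pd/C (10 wt % Pd on carbon), THF/MeOH (1:1), rt
Reagents that add atoms: none
Why: neutral catalytic hydrogenolysis cleaves all eight benzyl aryl ethers while the flavone double bond, both carbonyl groups and the C2 stereocentre, which racemises only through acid- or base-induced ring opening, should remain untouched.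

Compound list
1 | 3,4-dihydroxyphenylacetic acid | OC(=O)Cc1ccc(O)c(O)c1 | starting material
2 | benzyl 2-[3,4-bis(benzyloxy)phenyl]acetate | O=C(Cc1ccc(OCc2ccccc2)c(OCc2ccccc2)c1)OCc1ccccc1 | intermediate
3 | benzyl 2-[4,5-bis(benzyloxy)-2-bromophenyl]acetate | O=C(Cc1cc(OCc2ccccc2)c(OCc2ccccc2)cc1Br)OCc1ccccc1 | intermediate
4 | 2-[4,5-bis(benzyloxy)-2-bromophenyl]-N-methoxy-N-methylacetamide | CON(C)C(=O)Cc1cc(OCc2ccccc2)c(OCc2ccccc2)cc1Br | intermediate
5 | methyl acetoacetate | COC(=O)CC(C)=O | starting material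
6 | dilithio methyl acetoacetate dianion | [Li+].[Li+].COC(=O)[CH-]C(=O)[CH2-] | intermediate (not isolated)
7 | methyl 6-[4,5-bis(benzyloxy)-2-bromophenyl]-3,5-dioxohexanoate | COC(=O)CC(=O)CC(=O)Cc1cc(OCc2ccccc2)c(OCc2ccccc2)cc1Br | intermediate
8 | 2-[4,5-bis(benzyloxy)-2-bromophenyl]cyclohexane-1,3,5-trione | O=C1CC(=O)C(c2cc(OCc3ccccc3)c(OCc3ccccc3)cc2Br)C(=O)C1 | intermediate (not isolated)
9 | 2-[4,5-bis(benzyloxy)-2-bromophenyl]benzene-1,3,5-triol | Oc1cc(O)c(-c2cc(OCc3ccccc3)c(OCc3ccccc3)cc2Br)c(O)c1 | intermediate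
10 | 1-[3-(4,5-bis(benzyloxy)-2-bromophenyl)-2,4,6-trihydroxyphenyl]ethan-1-iminium chloride | CC(=[NH2+])c1c(O)cc(O)c(-c2cc(OCc3ccccc3)c(OCc3ccccc3)cc2Br)c1O.[Cl-] | intermediate (not isolated)
11 | 1-[3-(4,5-bis(benzyloxy)-2-bromophenyl)-2,4,6-trihydroxyphenyl]ethan-1-one | CC(=O)c1c(O)cc(O)c(-c2cc(OCc3ccccc3)c(OCc3ccccc3)cc2Br)c1O | intermediate
12 | 1-[4,6-bis(benzyloxy)-3-(4,5-bis(benzyloxy)-2-bromophenyl)-2-hydroxyphenyl]ethan-1-one | CC(=O)c1c(OCc2ccccc2)cc(OCc2ccccc2)c(-c2cc(OCc3ccccc3)c(OCc3ccccc3)cc2Br)c1O | intermediate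
13 | 3,4-bis(benzyloxy)benzaldehyde | O=Cc1ccc(OCc2ccccc2)c(OCc2ccccc2)c1 | starting material
14 | (E)-1-[4,6-bis(benzyloxy)-3-(4,5-bis(benzyloxy)-2-bromophenyl)-2-hydroxyphenyl]-3-[3,4-bis(benzyloxy)phenyl]prop-2-en-1-one | O=C(/C=C/c1ccc(OCc2ccccc2)c(OCc2ccccc2)c1)c1c(OCc2ccccc2)cc(OCc2ccccc2)c(-c2cc(OCc3ccccc3)c(OCc3ccccc3)cc2Br)c1O | intermediate
15 | 5,7-bis(benzyloxy)-8-[4,5-bis(benzyloxy)-2-bromophenyl]-2-[3,4-bis(benzyloxy)phenyl]-4H-chromen-4-one | O=c1cc(-c2ccc(OCc3ccccc3)c(OCc3ccccc3)c2)oc2c(-c3cc(OCc4ccccc4)c(OCc4ccccc4)cc3Br)c(OCc3ccccc3)cc(OCc3ccccc3)c12 | intermediate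
16 | 5,7-bis(benzyloxy)-8-[4,5-bis(benzyloxy)-2-(4,4,5,5-tetramethyl-1,3,2-dioxaborolan-2-yl)phenyl]-2-[3,4-bis(benzyloxy)phenyl]-4H-chromen-4-one | CC1(C)OB(c2cc(OCc3ccccc3)c(OCc3ccccc3)cc2-c2c(OCc3ccccc3)cc(OCc3ccccc3)c3c(=O)cc(-c4ccc(OCc5ccccc5)c(OCc5ccccc5)c4)oc23)OC1(C)C | intermediate
17 | 5,7-dihydroxychromone | O=c1ccoc2cc(O)cc(O)c12 | starting material
18 | 5,7-bis(benzyloxy)-4H-chromen-4-one | O=c1ccoc2cc(OCc3ccccc3)cc(OCc3ccccc3)c12 | intermediate
19 | (2R)-5,7-bis(benzyloxy)-2-{4,5-bis(benzyloxy)-2-[5,7-bis(benzyloxy)-2-(3,4-bis(benzyloxy)phenyl)-4-oxo-4H-chromen-8-yl]phenyl}-2,3-dihydro-4H-chromen-4-one | O=C1C[C@H](c2cc(OCc3ccccc3)c(OCc3ccccc3)cc2-c2c(OCc3ccccc3)cc(OCc3ccccc3)c3c(=O)cc(-c4ccc(OCc5ccccc5)c(OCc5ccccc5)c4)oc23)Oc2cc(OCc3ccccc3)cc(OCc3ccccc3)c21 | intermediate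
20 | (2R)-2-{2-[2-(3,4-dihydroxyphenyl)-5,7-dihydroxy-4-oxo-4H-chromen-8-yl]-4,5-dihydroxyphenyl}-5,7-dihydroxy-2,3-dihydro-4H-chromen-4-one | O=C1C[C@H](c2cc(O)c(O)cc2-c2c(O)cc(O)c3c(=O)cc(-c4ccc(O)c(O)c4)oc23)Oc2cc(O)cc(O)c21 | target

Total step count: 13. Longest linear sequence: 12 steps (steps 1 to 10, 12 and 13, from 3,4-dihydroxyphenylacetic acid).

Steps most likely to fail

Step 5. O-acylation to the 4-hydroxy-2-pyranone, or retro-Claisen cleavage of the chain, may outrun C-acylation at the benzylic carbon. The fallback gives up ring construction and makes the crowded biaryl bond by cross-coupling on a preformed flavone; it sets out from 13 and rejoins the route at 15. Commercial 1-[2,4-bis(benzyloxy)-6-hydroxyphenyl]ethan-1-one would be iodinated ortho to its free phenol (N-iodosuccinimide, CH2Cl2) to 1-[4,6-bis(benzyloxy)-2-hydroxy-3-iodophenyl]ethan-1-one F1. Claisen–Schmidt condensation of F1 with 13 (KOH, EtOH) would give (E)-1-[4,6-bis(benzyloxy)-2-hydroxy-3-iodophenyl]-3-[3,4-bis(benzyloxy)phenyl]prop-2-en-1-one F2, and I2/DMSO would close it to 5,7-bis(benzyloxy)-2-[3,4-bis(benzyloxy)phenyl]-8-iodo-4H-chromen-4-one F3. In parallel, commercial 1,2-bis(benzyloxy)benzene would be dibrominated (Br2, AcOH) to 1,2-bis(benzyloxy)-4,5-dibromobenzene F4, and a single bromine–lithium exchange (n-BuLi, THF, −78 °C) followed by B(Oi-Pr)3 and acid would give [4,5-bis(benzyloxy)-2-bromophenyl]boronic acid F5. Suzuki–Miyaura coupling of F3 with F5 (Pd(PPh3)4, K2CO3, DME/H2O, 80 °C), in which the aryl iodide reacts ahead of the aryl bromide, should then give 15.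

Step 12. Transfer of the crowded ortho-biaryl group from boron to rhodium and its insertion into the electron-rich chromone may be slower than protodeboronation, or the facial discrimination may be poor with so large a nucleophile. The fallback builds the flavanone through a chalcone and separates the enantiomers; it sets out from 15 and rejoins at 19. Reductive carbonylation of 15 (Pd(OAc)2, di(1-adamantyl)-n-butylphosphine, CO/H2, TMEDA, toluene, 100 °C) would give 4,5-bis(benzyloxy)-2-{5,7-bis(benzyloxy)-2-[3,4-bis(benzyloxy)phenyl]-4-oxo-4H-chromen-8-yl}benzaldehyde F6. Claisen–Schmidt condensation of F6 with commercial 1-[2,4-bis(benzyloxy)-6-hydroxyphenyl]ethan-1-one (KOH, EtOH/THF, rt) would give the 2'-hydroxychalcone F7, and oxa-Michael closure (NaOAc, EtOH, reflux) the racemic flavanone F8. Preparative chromatography of F8 on a chiral stationary phase would deliver 19. The (2S) antipode F9 can be returned to the racemate by renewed treatment with NaOAc in hot ethanol, through reversible opening to F7.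

Step 7. Benzylation may fall on the hindered hydroxyl next to the aryl group, or go on to the tri-ether, which would later direct ring closure to the 6-aryl isomer. The fallback replaces selective protection by selective deprotection; it sets out from 11 and rejoins at 12. Exhaustive benzylation (BnBr, Cs2CO3, DMF, 80 °C) would give 1-[2,4,6-tris(benzyloxy)-3-(4,5-bis(benzyloxy)-2-bromophenyl)phenyl]ethan-1-one F10. Chelation-directed mono-debenzylation of F10 (MgBr2·OEt2, toluene/Et2O, 70 °C) should then remove the benzyl group ortho to the carbonyl that is forced out of plane by its two neighbours, as the more hindered ortho ether is the one cleaved in polyalkoxyacetophenones, and so give 12.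

Further compounds
F1 | step 5 | 1-[4,6-bis(benzyloxy)-2-hydroxy-3-iodophenyl]ethan-1-one | CC(=O)c1c(OCc2ccccc2)cc(OCc2ccccc2)c(I)c1O
F2 | step 5 | (E)-1-[4,6-bis(benzyloxy)-2-hydroxy-3-iodophenyl]-3-[3,4-bis(benzyloxy)phenyl]prop-2-en-1-one | O=C(/C=C/c1ccc(OCc2ccccc2)c(OCc2ccccc2)c1)c1c(OCc2ccccc2)cc(OCc2ccccc2)c(I)c1O
F3 | step 5 | 5,7-bis(benzyloxy)-2-[3,4-bis(benzyloxy)phenyl]-8-iodo-4H-chromen-4-one | O=c1cc(-c2ccc(OCc3ccccc3)c(OCc3ccccc3)c2)oc2c(I)c(OCc3ccccc3)cc(OCc3ccccc3)c12
F4 | step 5 | 1,2-bis(benzyloxy)-4,5-dibromobenzene | Brc1cc(OCc2ccccc2)c(OCc2ccccc2)cc1Br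
F5 | step 5 | [4,5-bis(benzyloxy)-2-bromophenyl]boronic acid | OB(O)c1cc(OCc2ccccc2)c(OCc2ccccc2)cc1Br
F6 | step 12 | 4,5-bis(benzyloxy)-2-{5,7-bis(benzyloxy)-2-[3,4-bis(benzyloxy)phenyl]-4-oxo-4H-chromen-8-yl}benzaldehyde | O=Cc1cc(OCc2ccccc2)c(OCc2ccccc2)cc1-c1c(OCc2ccccc2)cc(OCc2ccccc2)c2c(=O)cc(-c3ccc(OCc4ccccc4)c(OCc4ccccc4)c3)oc12
F7 | step 12 | (E)-3-{4,5-bis(benzyloxy)-2-[5,7-bis(benzyloxy)-2-(3,4-bis(benzyloxy)phenyl)-4-oxo-4H-chromen-8-yl]phenyl}-1-[2,4-bis(benzyloxy)-6-hydroxyphenyl]prop-2-en-1-one | O=C(/C=C/c1cc(OCc2ccccc2)c(OCc2ccccc2)cc1-c1c(OCc2ccccc2)cc(OCc2ccccc2)c2c(=O)cc(-c3ccc(OCc4ccccc4)c(OCc4ccccc4)c3)oc12)c1c(O)cc(OCc2ccccc2)cc1OCc1ccccc1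
F8 | step 12 | racemic 5,7-bis(benzyloxy)-2-{4,5-bis(benzyloxy)-2-[5,7-bis(benzyloxy)-2-(3,4-bis(benzyloxy)phenyl)-4-oxo-4H-chromen-8-yl]phenyl}-2,3-dihydro-4H-chromen-4-one | O=C1CC(c2cc(OCc3ccccc3)c(OCc3ccccc3)cc2-c2c(OCc3ccccc3)cc(OCc3ccccc3)c3c(=O)cc(-c4ccc(OCc5ccccc5)c(OCc5ccccc5)c4)oc23)Oc2cc(OCc3ccccc3)cc(OCc3ccccc3)c21
F9 | step 12 | (2S)-5,7-bis(benzyloxy)-2-{4,5-bis(benzyloxy)-2-[5,7-bis(benzyloxy)-2-(3,4-bis(benzyloxy)phenyl)-4-oxo-4H-chromen-8-yl]phenyl}-2,3-dihydro-4H-chromen-4-one | O=C1C[C@@H](c2cc(OCc3ccccc3)c(OCc3ccccc3)cc2-c2c(OCc3ccccc3)cc(OCc3ccccc3)c3c(=O)cc(-c4ccc(OCc5ccccc5)c(OCc5ccccc5)c4)oc23)Oc2cc(OCc3ccccc3)cc(OCc3ccccc3)c21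
F10 | step 7 | 1-[2,4,6-tris(benzyloxy)-3-(4,5-bis(benzyloxy)-2-bromophenyl)phenyl]ethan-1-one | CC(=O)c1c(OCc2ccccc2)cc(OCc2ccccc2)c(-c2cc(OCc3ccccc3)c(OCc3ccccc3)cc2Br)c1OCc1ccccc1
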